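**Retrosynthetic overview**
- The target is cut at the C8–CH2 bond (B-alkyl Suzuki–Miyaura) into a (2S)-8-bromo-5,7-dimethoxyflavan and a 2-vinylphenol carrying the second aryl ring.
- The bromide comes from (2S)-5,7-dimethoxyflavan by C8-selective bromination.
- Ring C, the only ring that is formed, is closed in one step by hetero-Diels–Alder addition of styrene to the A-ring ortho-quinone methide under a chiral Brønsted acid; this makes C4–C3 and O1–C2 and sets C2.
- The vinylphenol comes from 2,6-dimethoxytoluene by C–H borylation/oxidation, ortho-formylation and methylenation; both benzene rings are bought.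

Assumption 1: the biogenesis of this compound is not documented, so ring C is taken to arise by [4+2] capture of an A-ring ortho-quinone methide by a styrene (C6–C2) unit, the same ortho-quinone methide logic that would explain the ArCH2–CH2Ar′ bridge.
Assumption 2: the enantiomer of the acid that gives 2S in step 5 is chosen by trial; the sense is checked on the first run (CD/chiral HPLC of 10).

**Route**

Step 1
Reactants: 1 2,6-dimethoxytoluene
Product: 3 3,5-dimethoxy-4-methylphenol, via arylboronate 2 (not isolated)
Conditions: [Ir(OMe)(cod)]2 (1.5 mol%), dtbpy (3 mol%), B2pin2 (1.0 equiv), THF, 80 °C; then 30% H2O2, aq NaOH, 0 °C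
Reagents that add atoms: hydrogen peroxide, OO
Why: Sterically governed Ir-catalysed C–H borylation (Hartwig–Miyaura type) takes the only ring C–H without an ortho substituent (para to CH3), and ipso-oxidation of the C–B bond gives the phenol in the same flask.

Step 2
Reactants: 3 3,5-dimethoxy-4-methylphenol
Product: 4 6-hydroxy-2,4-dimethoxy-3-methylbenzaldehyde
Conditions: MgCl2, Et3N, (CH2O)n, MeCN, reflux
Reagents that add atoms: formaldehyde (as paraformaldehyde), C=O
Why: Casnati–Skattebøl ortho-formylation through the magnesium phenoxide is ortho-specific, the two ortho positions of 3 are equivalent and para is blocked by CH3, so one aldehyde forms (a second CH2O acts as hydride acceptor).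

Step 3
Reactants: 4 6-hydroxy-2,4-dimethoxy-3-methylbenzaldehyde
Product: 5 2-ethenyl-3,5-dimethoxy-4-methylphenol
Conditions: Ph3PCH3Br (2.5 equiv), KOtBu (2.5 equiv), THF, 0 → 50 °C
Reagents that add atoms: methyltriphenylphosphonium bromide, C[P+](c1ccccc1)(c1ccccc1)c1ccccc1.[Br-]
Why: Wittig methylenation, in which the first equivalent of ylide only deprotonates the phenol and the excess converts the hindered phenoxide aldehyde into the styrene.

Step 4
Reactants: 6 2-hydroxy-4,6-dimethoxybenzaldehyde
Product: 7 2-(hydroxymethyl)-3,5-dimethoxyphenol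
Conditions: NaBH4, THF/MeOH, 0 °C, 20 min; pH 7 work-up, used crude and cold
Reagents that add atoms: none
Why: Borohydride reduction of the salicylaldehyde, run cold and briefly with neutral work-up because this very electron-rich salicyl alcohol ionises easily and would otherwise over-reduce or oligomerise.

Step 5
Reactants: 7 2-(hydroxymethyl)-3,5-dimethoxyphenol; 8 styrene
Product: 10 (2S)-5,7-dimethoxy-2-phenyl-3,4-dihydro-2H-chromene, via ortho-quinone methide 9 (not isolated)
Conditions: 7 added over 8 h to styrene (10 equiv) and 3,3′-bis(2,4,6-triisopropylphenyl)-H8-BINOL N-triflylphosphoramide (5 mol%; the antipode that gives 2S), 4 Å MS, CH2Cl2, −30 °C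
Reagents that add atoms: none
Why: Proposed new method: chiral-Brønsted-acid-catalysed inverse-demand hetero-Diels–Alder reaction of an unsubstituted (CH2) ortho-quinone methide with styrene, in which the acid dehydrates 7 to 9 and holds it by hydrogen bonding in its chiral pocket, the styrene CH2 terminus bonds to the methide carbon first (so Ph ends at C2) and the C2–O bond closes within the ion pair on one face to give 2S; the closest known reaction type is the N-triflylphosphoramide-catalysed asymmetric [4+2] of in situ ortho-quinone methides from ortho-hydroxybenzhydryl alcohols with styrenes (there C4 carries an aryl group, here it does not), together with the racemic acid- or heat-promoted salicyl alcohol/styrene route to flavans.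

Step 6
Reactants: 10 (2S)-5,7-dimethoxy-2-phenyl-3,4-dihydro-2H-chromene
Product: 11 (2S)-8-bromo-5,7-dimethoxy-2-phenyl-3,4-dihydro-2H-chromene
Conditions: NBS (1.0 equiv), CH2Cl2, −78 → −20 °C
Reagents that add atoms: N-bromosuccinimide, O=C1CCC(=O)N1Br
Why: Electrophilic aromatic bromination, which in 5,7-dialkoxyflavans prefers C8 (between O1 and 7-OMe) over C6 (between two OMe) as known for NBS on catechin tetra-ethers, with one equivalent at low temperature to avoid the 6,8-dibromide (the remaining ArH must show NOE to both OMe groups).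

Step 7
Reactants: 5 2-ethenyl-3,5-dimethoxy-4-methylphenol; 11 (2S)-8-bromo-5,7-dimethoxy-2-phenyl-3,4-dihydro-2H-chromene
Product: 13 2-{2-[(2S)-5,7-dimethoxy-2-phenyl-3,4-dihydro-2H-chromen-8-yl]ethyl}-3,5-dimethoxy-4-methylphenol, via bis-9-BBN adduct 12 (not isolated)
Conditions: 5 (1.3 equiv), 9-BBN (2.8 equiv), THF, 0 °C → rt; then 11, Pd(OAc)2 (5 mol%), SPhos (10 mol%), 3 M aq K3PO4, 65 °C
Reagents that add atoms: none
Why: 9-BBN first caps the phenol as a borinate and then hydroborates the styrene anti-Markovnikov, and B-alkyl Suzuki–Miyaura coupling (Pd/SPhos for a hindered, electron-rich aryl bromide) forms the C8–CH2 bond while aqueous base frees the phenol and C2 is untouched.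

**Compound list**

1 | 2,6-dimethoxytoluene | COc1cccc(OC)c1C | starting material
2 | 2-(3,5-dimethoxy-4-methylphenyl)-4,4,5,5-tetramethyl-1,3,2-dioxaborolane | COc1cc(B2OC(C)(C)C(C)(C)O2)cc(OC)c1C | intermediate
3 | 3,5-dimethoxy-4-methylphenol | COc1cc(O)cc(OC)c1C | intermediate
4 | 6-hydroxy-2,4-dimethoxy-3-methylbenzaldehyde | COc1cc(O)c(C=O)c(OC)c1C | intermediate
5 | 2-ethenyl-3,5-dimethoxy-4-methylphenol | COc1cc(O)c(C=C)c(OC)c1C | intermediate
6 | 2-hydroxy-4,6-dimethoxybenzaldehyde | COc1cc(O)c(C=O)c(OC)c1 | starting material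
7 | 2-(hydroxymethyl)-3,5-dimethoxyphenol | COc1cc(O)c(CO)c(OC)c1 | intermediate
8 | styrene | C=Cc1ccccc1 | starting material
9 | 3,5-dimethoxy-6-methylidenecyclohexa-2,4-dien-1-one (ortho-quinone methide) | COC1=CC(=O)C(=C)C(OC)=C1 | intermediate
10 | (2S)-5,7-dimethoxy-2-phenyl-3,4-dihydro-2H-chromene [(2S)-5,7-dimethoxyflavan] | COc1cc(OC)c2c(c1)O[C@H](c1ccccc1)CC2 | intermediate
11 | (2S)-8-bromo-5,7-dimethoxy-2-phenyl-3,4-dihydro-2H-chromene | COc1cc(OC)c2c(c1Br)O[C@H](c1ccccc1)CC2 | intermediate
12 | bis-9-BBN adduct of 5 (aryl O–B borinate and ArCH2CH2–B alkylborane) | COc1cc(OB2C3CCCC2CCC3)c(CCB2C3CCCC2CCC3)c(OC)c1C | intermediate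
13 | 2-{2-[(2S)-5,7-dimethoxy-2-phenyl-3,4-dihydro-2H-chromen-8-yl]ethyl}-3,5-dimethoxy-4-methylphenol (CNP0000262.1) | COc1cc(O)c(CCc2c(OC)cc(OC)c3c2O[C@H](c2ccccc2)CC3)c(OC)c1C | target

**Count**

Total steps: 7. Longest linear sequence: 4 (steps 4, 5, 6, 7 or steps 1, 2, 3, 7).

**Three steps most likely to fail**

Step 5 is the riskiest. The ortho-quinone methide 9 is strongly stabilised and the product ring is a very good arene nucleophile, so Friedel–Crafts oligomerisation competes with cycloaddition. Enantiocontrol without a C4 substituent is also untested. The fallback sets out from 6 and comes back at 10, and closes ring C by C–O bond formation at a preset carbinol centre instead. Claisen–Schmidt condensation of 6 with acetophenone (KOH, EtOH) gives (E)-3-(2-hydroxy-4,6-dimethoxyphenyl)-1-phenylprop-2-en-1-one F1. Hydrogenation (H2, Pd/C, EtOAc) saturates the alkene to 3-(2-hydroxy-4,6-dimethoxyphenyl)-1-phenylpropan-1-one F2. Noyori transfer hydrogenation (RuCl[(R,R)-TsDPEN](p-cymene), HCO2H/Et3N) gives (1R)-3-(2-hydroxy-4,6-dimethoxyphenyl)-1-phenylpropan-1-ol F3. Mitsunobu cyclisation (PPh3, DIAD, THF, 0 °C) closes the ring with inversion to give 10, and the route continues at step 6.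

Step 7 is the next risk. The free, acid-sensitive vinylphenol must be hydroborated, and the aryl bromide is di-ortho-substituted and electron-rich, so oxidative addition is slow and β-hydride elimination can compete. The fallback sets out from 11 (with 4 as the second branch) and comes back at 13, and replaces the Pd coupling by olefination and hydrogenation. Bromine–lithium exchange on 11 (n-BuLi, THF, −78 °C) and quenching with DMF gives (2S)-5,7-dimethoxy-2-phenyl-3,4-dihydro-2H-chromene-8-carbaldehyde F7. Separately, 4 is reduced (NaBH4, 0 °C) to 2-(hydroxymethyl)-3,5-dimethoxy-4-methylphenol F8, and PPh3·HBr (MeCN, reflux) converts it into (6-hydroxy-2,4-dimethoxy-3-methylbenzyl)triphenylphosphonium bromide F9. Wittig reaction of F9 (KOtBu, 2.2 equiv, THF, 0 °C) with F7 gives 2-{(E)-2-[(2S)-5,7-dimethoxy-2-phenyl-3,4-dihydro-2H-chromen-8-yl]ethenyl}-3,5-dimethoxy-4-methylphenol F10 (an E/Z mixture is acceptable). Hydrogenation (H2, 1 atm, Pd/C, EtOAc) reduces the alkene to 13.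

Step 6 is the third risk, because C6 bromination or dibromination would cost material after the stereocentre is set. The fallback sets out from 6 and comes back at 11, and places the bromine before ring C exists, where the free phenol directs ortho and the position can be proven on a simple compound. Amine-catalysed ortho-bromination of 6 (NBS, i-Pr2NH cat., CH2Cl2, 0 °C) gives 3-bromo-2-hydroxy-4,6-dimethoxybenzaldehyde F4. NaBH4 (THF/MeOH, 0 °C) gives 2-bromo-6-(hydroxymethyl)-3,5-dimethoxyphenol F5. Under the conditions of step 5 this loses water to 2-bromo-3,5-dimethoxy-6-methylidenecyclohexa-2,4-dien-1-one F6, which adds styrene 8 to give 11 directly.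

**Further compounds**

F1 | step 5 | (E)-3-(2-hydroxy-4,6-dimethoxyphenyl)-1-phenylprop-2-en-1-one | COc1cc(O)c(/C=C/C(=O)c2ccccc2)c(OC)c1
F2 | step 5 | 3-(2-hydroxy-4,6-dimethoxyphenyl)-1-phenylpropan-1-one | COc1cc(O)c(CCC(=O)c2ccccc2)c(OC)c1
F3 | step 5 | (1R)-3-(2-hydroxy-4,6-dimethoxyphenyl)-1-phenylpropan-1-ol | COc1cc(O)c(CC[C@@H](O)c2ccccc2)c(OC)c1
F4 | step 6 | 3-bromo-2-hydroxy-4,6-dimethoxybenzaldehyde | COc1cc(OC)c(C=O)c(O)c1Br
F5 | step 6 | 2-bromo-6-(hydroxymethyl)-3,5-dimethoxyphenol | COc1cc(OC)c(CO)c(O)c1Br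
F6 | step 6 | 2-bromo-3,5-dimethoxy-6-methylidenecyclohexa-2,4-dien-1-one | COC1=C(Br)C(=O)C(=C)C(OC)=C1
F7 | step 7 | (2S)-5,7-dimethoxy-2-phenyl-3,4-dihydro-2H-chromene-8-carbaldehyde | COc1cc(OC)c2c(c1C=O)O[C@H](c1ccccc1)CC2
F8 | step 7 | 2-(hydroxymethyl)-3,5-dimethoxy-4-methylphenol | COc1cc(O)c(CO)c(OC)c1C
F9 | step 7 | (6-hydroxy-2,4-dimethoxy-3-methylbenzyl)triphenylphosphonium bromide | COc1cc(O)c(C[P+](c2ccccc2)(c2ccccc2)c2ccccc2)c(OC)c1C.[Br-]
F10 | step 7 | 2-{(E)-2-[(2S)-5,7-dimethoxy-2-phenyl-3,4-dihydro-2H-chromen-8-yl]ethenyl}-3,5-dimethoxy-4-methylphenol | COc1cc(O)c(/C=C/c2c(OC)cc(OC)c3c2O[C@H](c2ccccc2)CC3)c(OC)c1C
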